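All constants were chosen freely; what happens was integrated by code.

We must pick one of four ways to run this flask.

| flask | electrophile | free base | protonated nucleophile | remark | time |
|---|---|---|---|---|---|
| alpha | 0.20 M | 0.220 M | 0.240 M | one stirred flow tank at steady state, fed with the mixture as stated, mean residence time 7.50 d |  |
| gamma | 0.20 M (fed, over 1.25 d) | 0.220 M | 0.240 M | all but electrophile at the start; electrophile goes in evenly over 1.25 d, the run ends at 2.5 d | 2.5 d |
| zeta | 0.20 M | 0.220 M | 0.240 M | a single well-mixed tank run continuously and read at steady state, 2.5 d in it on average |  |
| theta | 0.20 M | 0.220 M | 0.240 M | a closed flask charged with all of it at once and left for 2.5 d | 2.5 d |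

    acid set free → by-product carried off (k1 = 0.0142 /h)
    nucleophile + acid set free ⇌ protonated nucleophile, settled at all times (K2 = 7000 /M)
    electrophile + nucleophile → acid set free + target (k3 = 0.148 /M/h)
    acid set free + free base ⇌ salt of the base (K4 = 1.19 × 10⁵ /M, k4 = 1.71 /M/h)

- the stated concentrations are those of everything mixed, before any reaction; amounts are the same in each set-up
- the feed brings no volume worth counting
- run time (gamma): 2.5 d

- the set-up with the highest amount of target at the outlet or at the end, in percent of the electrophile put in ("none" if the first two lie within 2 percentage points) (alpha / gamma / zeta / theta / none)
- amount of target at the outlet or at the end, in percent of the electrophile put in, alpha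
- amount of target at the outlet or at the end, in percent of the electrophile put in, gamma
- amount of target at the outlet or at the end, in percent of the electrophile put in, zeta
- amount of target at the outlet or at the end, in percent of the electrophile put in, theta

Two of us disagree before any run. The first holds that the base strips the acid at once. Its binding constant beats the nucleophile's, and by its forward step alone, in theta as charged, free acid has a half-life of 0.077 d, against a run of 2.5 d. So the nucleophile stands free at about 0.220 M, and theta keeps 14.2% of its electrophile.

I hold otherwise. The protonated nucleophile is the resting state, and the free acid that the base can reach starts at 0.00586 M, which is less than the base charge. Let n be free nucleophile and h free acid. Their product is protonated nucleophile over its binding constant. Each target lowers n − h by two, since it takes one nucleophile and gives one acid. Each acid lost raises n − h by one.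

Let L be the first-order loss of free acid, by base and by-product together: 0.390 /h. Let p be the target rate constant times electrophile: 0.0296 /h. When n − h stands still, L h equals 2 p n. Solving gives the balance level of free nucleophile, 0.0150 M.

Now I count the fraction left. Electrophile falls at the target rate constant times this level. Theta keeps 87.5%, so it makes 12.5%. The alpha tank keeps 71.4%, so it makes 28.6%. Gamma's electrophile stays 1.88 d on average, which keeps 90.5%.

The forecast takes my side: “the slow base step must release it from its protonated form”. It gives alpha 22.6%, gamma 9.2%, zeta 9.5% and theta 10.8%, and it names alpha. My figures for alpha and theta stand higher.

The simulation gives alpha 22.6%, gamma 9.25%, zeta 9.51% and theta 10.5%, and the best is alpha.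

Theta reads free nucleophile 0.0132 M at 2.50 d, far below the base charge. The first view is right that the base takes up acid: at 25.0 d theta holds salt of the base at 0.204 M, with free base down to 7.49% of its charge. Yet free nucleophile in theta then reads 0.00551 M, still far below the base charge. A neighbour of gamma carries 0.55 M of free base. The level becomes 0.0235 M, and the same average stay keeps 85.5% of the electrophile. That neighbour reads free nucleophile 0.0213 M at 2.50 d, target 14.1% and electrophile left 85.9%.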